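**Retrosynthetic overview**
- Both rings are closed in the last step by one cation–olefin cascade on an acyclic chain: a tertiary methyl ether ionises to the C4 cation, ring A closes (C4–C5), then ring B (C10–C9).
- A CH2SiMe3 group on C8 ends the cascade as the 8(17)-methylene; a chiral counter-anion is relied on to set C5, C9 and C10.
- The acyclic precursor is cut at C9–C11 (B-alkyl Suzuki coupling) into a (Z)-iodoalkenyl allylsilane and a five-carbon alkene that already carries C13, C14 and the acetate.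
- The iodoalkene comes from geraniol (methoxymercuration, bromide, propargylation, silylmethyl-cupration/iodination).
- The side-chain piece comes from acetoxyacetaldehyde by syn-selective asymmetric crotylboration.

Assumption: the (S,S)-catalyst of step 8 is taken to give the 5S,9S,10S series; if the first run shows the opposite sense, its (R,R)-antipode is used under the same conditions.

**Step 1**
Reactants: 1 geraniol
Product: 3 (2E)-7-methoxy-3,7-dimethyloct-2-en-1-ol, via acetoxymercurio adduct 2 (not isolated)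
Conditions: Hg(OAc)2, MeOH, 0 °C → rt; then NaBH4, 3 M NaOH, 0 °C
Reagents that add atoms: methanol (CO)
Why: Alkoxymercuration–demercuration (Markovnikov): the remote 6,7-alkene reacts before the 2,3-alkene, which is deactivated by the allylic oxygen, and methanol enters at the tertiary carbon; no stereocentre is formed.

**Step 2**
Reactants: 3 (2E)-7-methoxy-3,7-dimethyloct-2-en-1-ol
Product: 4 (2E)-1-bromo-7-methoxy-3,7-dimethyloct-2-ene
Conditions: CBr4, PPh3, CH2Cl2, 0 °C
Reagents that add atoms: carbon tetrabromide (BrC(Br)(Br)Br)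
Why: Appel bromination is an SN2 displacement at the primary allylic carbon under neutral conditions, so the E-alkene and the tertiary ether are untouched.

**Step 3**
Reactants: 4 (2E)-1-bromo-7-methoxy-3,7-dimethyloct-2-ene; 5 propargyl bromide
Product: 8 (5E)-10-methoxy-6,10-dimethylundec-5-en-1-yne, via 1,3-dilithiopropyne 6 (not isolated), via lithium acetylide 7 (not isolated)
Conditions: 5, n-BuLi (2 equiv), TMEDA, Et2O–hexane, −78 °C; then 4, −78 °C → rt; H2O
Reagents that add atoms: none
Why: Alkylation of 1,3-dilithiopropyne takes place at its sp3 carbon by SN2 attack on the allylic bromide without allylic transposition, and the remaining acetylide is protonated on work-up.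

**Step 4**
Reactants: 8 (5E)-10-methoxy-6,10-dimethylundec-5-en-1-yne
Product: 10 (1Z,5E)-1-iodo-10-methoxy-6,10-dimethyl-2-[(trimethylsilyl)methyl]undeca-1,5-diene, via alkenylcopper 9 (not isolated)
Conditions: Me3SiCH2MgCl, CuBr·SMe2, LiBr, THF–Et2O, −10 °C → rt; then I2, −40 °C
Reagents that add atoms: (trimethylsilyl)methylmagnesium chloride (C[Si](C)(C)C[Mg]Cl); iodine (II)
Why: Normant syn-carbocupration puts the silylmethyl group on the internal carbon and copper on the terminal carbon, and iodinolysis with retention fixes the trisubstituted alkene with CH2SiMe3 cis to iodine.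

**Step 5**
Reactants: 11 (2Z)-but-2-ene-1,4-diyl diacetate
Product: 13 2-oxoethyl acetate, via ozonide 12 (not isolated)
Conditions: O3, CH2Cl2, −78 °C; then Me2S, −78 °C → rt; distilled and used at once
Reagents that add atoms: ozone ([O-][O+]=O)
Why: Ozonolysis with reductive work-up cleaves the symmetric alkene into two molecules of the aldehyde; no stereocentre is involved.

**Step 6**
Reactants: 13 2-oxoethyl acetate; 14 cis-but-2-ene
Product: 19 (2S,3R)-2-hydroxy-3-methylpent-4-en-1-yl acetate, via (Z)-crotylpotassium 15 (not isolated), via methoxyborate complex 16 (not isolated), via (Z)-crotylborane 17 (not isolated), via borinate ester 18 (not isolated)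
Conditions: 14, n-BuLi, KOt-Bu, THF, −78 → −45 °C; (−)-Ipc2BOMe [(−)-B-methoxydiisopinocampheylborane, from (+)-α-pinene], −78 °C; BF3·OEt2; then 13, −78 °C; HOCH2CH2NH2, Et2O, 0 °C → rt
Reagents that add atoms: none
Why: Brown crotylboration runs through a closed chair transition state, so the Z-crotyl geometry gives the syn methyl/hydroxyl pair and the (−)-Ipc ligands direct attack to the Si face of the aldehyde, setting 2S and 3R (C14 and C13 of the target); the non-oxidative ethanolamine work-up spares the acetate.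

**Step 7**
Reactants: 19 (2S,3R)-2-hydroxy-3-methylpent-4-en-1-yl acetate; 10 (1Z,5E)-1-iodo-10-methoxy-6,10-dimethyl-2-[(trimethylsilyl)methyl]undeca-1,5-diene
Product: 21 (2S,3R,6Z,10E)-2-hydroxy-15-methoxy-3,11,15-trimethyl-7-[(trimethylsilyl)methyl]hexadeca-6,10-dien-1-yl acetate, via alkylborane 20 (not isolated)
Conditions: 9-BBN dimer (2.2 equiv B–H), THF, 0 °C → rt; then 10, PdCl2(dppf) (5 mol%), AsPh3, Cs2CO3, DMF–H2O, rt
Reagents that add atoms: none
Why: B-alkyl Suzuki–Miyaura coupling: 9-BBN adds anti-Markovnikov to the terminal alkene (the free OH takes the second equivalent) and the alkylborane couples with the alkenyl iodide with retention of alkene geometry; no stereocentre is touched.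

**Step 8**
Reactants: 21 (2S,3R,6Z,10E)-2-hydroxy-15-methoxy-3,11,15-trimethyl-7-[(trimethylsilyl)methyl]hexadeca-6,10-dien-1-yl acetate
Product: 24 (2S,3R)-2-hydroxy-3-methyl-5-[(1S,4aS,8aS)-5,5,8a-trimethyl-2-methylidenedecahydronaphthalen-1-yl]pentyl acetate, via silyl ether 22 (not isolated), via cyclized silyl ether 23 (not isolated)
Conditions: 2-methylallyltrimethylsilane (1.2 equiv), (S,S)-IDPi [imidodiphosphorimidate acid from two (S)-3,3'-bis(3,5-bis(trifluoromethyl)phenyl)-1,1'-bi-2-naphthol units, both P=N–SO2CF3] (5 mol%), toluene, 0.01 M, −78 → −30 °C; then citric acid, MeOH, 0 °C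
Reagents that add atoms: none
Why: Proposed new method: the acid first silylates O14 with the methallylsilane (isobutene leaves) and is itself turned into the silylated ion pair, so no free Brønsted acid remains to protodesilylate the terminator; silyl transfer to the tertiary ether oxygen and loss of MeOSiMe3 gives the C4 cation inside the chiral anion, which closes ring A (C4–C5) and ring B (C10–C9) through the chair–chair fold (E-alkene gives the trans ring fusion, the C8=C9 geometry puts the side chain equatorial, the anion chooses the 5S,9S,10S antipode), and the β-silyl C8 cation gives Me3Si+ back to the anion, leaving the 8(17)-methylene and carrying the chain; closest known reaction types are the confined-acid asymmetric polyene cyclization of homofarnesol, silylium-based counteranion-directed asymmetric Hosomi–Sakurai allylation, and Lewis-acid SN1 ionisation of tertiary ethers in allylsilane-terminated cation–olefin cyclizations.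

**Compound list**
1 | geraniol | CC(C)=CCC/C(C)=C/CO | starting material
2 | (2E)-6-(acetoxymercurio)-7-methoxy-3,7-dimethyloct-2-en-1-ol | COC(C)(C)C([Hg]OC(C)=O)CC/C(C)=C/CO | intermediate
3 | (2E)-7-methoxy-3,7-dimethyloct-2-en-1-ol | COC(C)(C)CCC/C(C)=C/CO | intermediate
4 | (2E)-1-bromo-7-methoxy-3,7-dimethyloct-2-ene | COC(C)(C)CCC/C(C)=C/CBr | intermediate
5 | propargyl bromide (3-bromoprop-1-yne) | BrCC#C | starting material
6 | 1,3-dilithiopropyne | [Li]CC#C[Li] | intermediate
7 | lithium acetylide of 8 | COC(C)(C)CCC/C(C)=C/CCC#C[Li] | intermediate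
8 | (5E)-10-methoxy-6,10-dimethylundec-5-en-1-yne | COC(C)(C)CCC/C(C)=C/CCC#C | intermediate
9 | [(1Z,5E)-10-methoxy-6,10-dimethyl-2-[(trimethylsilyl)methyl]undeca-1,5-dien-1-yl]copper | COC(C)(C)CCC/C(C)=C/CC/C(C[Si](C)(C)C)=C/[Cu] | intermediate
10 | (1Z,5E)-1-iodo-10-methoxy-6,10-dimethyl-2-[(trimethylsilyl)methyl]undeca-1,5-diene | COC(C)(C)CCC/C(C)=C/CC/C(C[Si](C)(C)C)=C/I | intermediate
11 | (2Z)-but-2-ene-1,4-diyl diacetate | CC(=O)OC/C=C\COC(C)=O | starting material
12 | (1,2,4-trioxolane-3,5-diyl)bis(methylene) diacetate | CC(=O)OCC1OOC(COC(C)=O)O1 | intermediate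
13 | 2-oxoethyl acetate (acetoxyacetaldehyde) | CC(=O)OCC=O | intermediate
14 | cis-but-2-ene | C/C=C\C | starting material
15 | (Z)-but-2-enylpotassium | C/C=C\C[K] | intermediate
16 | potassium (Z)-but-2-enyl(methoxy)bis(isopinocampheyl)borate | [K+].C/C=C\C[B-](OC)([C@@H]1C[C@@H]2C[C@H]([C@H]1C)C2(C)C)[C@@H]1C[C@@H]2C[C@H]([C@H]1C)C2(C)C | intermediate
17 | (Z)-but-2-enylbis(isopinocampheyl)borane | C/C=C\CB([C@@H]1C[C@@H]2C[C@H]([C@H]1C)C2(C)C)[C@@H]1C[C@@H]2C[C@H]([C@H]1C)C2(C)C | intermediate
18 | (2S,3R)-2-[bis(isopinocampheyl)boryloxy]-3-methylpent-4-en-1-yl acetate | C=C[C@@H](C)[C@H](OB([C@@H]1C[C@@H]2C[C@H]([C@H]1C)C2(C)C)[C@@H]1C[C@@H]2C[C@H]([C@H]1C)C2(C)C)COC(C)=O | intermediate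
19 | (2S,3R)-2-hydroxy-3-methylpent-4-en-1-yl acetate | C=C[C@@H](C)[C@H](O)COC(C)=O | intermediate
20 | (2S,3R)-5-(9-borabicyclo[3.3.1]nonan-9-yl)-2-(9-borabicyclo[3.3.1]nonan-9-yloxy)-3-methylpentyl acetate | C(C[C@@H](C)[C@H](OB1C2CCCC1CCC2)COC(C)=O)B1C2CCCC1CCC2 | intermediate
21 | (2S,3R,6Z,10E)-2-hydroxy-15-methoxy-3,11,15-trimethyl-7-[(trimethylsilyl)methyl]hexadeca-6,10-dien-1-yl acetate | COC(C)(C)CCC/C(C)=C/CC/C(C[Si](C)(C)C)=C/CC[C@@H](C)[C@H](O)COC(C)=O | intermediate
22 | (2S,3R,6Z,10E)-15-methoxy-3,11,15-trimethyl-7-[(trimethylsilyl)methyl]-2-[(trimethylsilyl)oxy]hexadeca-6,10-dien-1-yl acetate | COC(C)(C)CCC/C(C)=C/CC/C(C[Si](C)(C)C)=C/CC[C@@H](C)[C@H](O[Si](C)(C)C)COC(C)=O | intermediate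
23 | (2S,3R)-3-methyl-5-[(1S,4aS,8aS)-5,5,8a-trimethyl-2-methylidenedecahydronaphthalen-1-yl]-2-[(trimethylsilyl)oxy]pentyl acetate | C=C1CC[C@H]2C(C)(C)CCC[C@]2(C)[C@H]1CC[C@@H](C)[C@H](O[Si](C)(C)C)COC(C)=O | intermediate
24 | (2S,3R)-2-hydroxy-3-methyl-5-[(1S,4aS,8aS)-5,5,8a-trimethyl-2-methylidenedecahydronaphthalen-1-yl]pentyl acetate, i.e. (13R,14S)-14-hydroxylabd-8(17)-en-15-yl acetate | C=C1CC[C@H]2C(C)(C)CCC[C@]2(C)[C@H]1CC[C@@H](C)[C@H](O)COC(C)=O | target

**Step count and risks**
Total steps: 8. Longest linear sequence: 6 (steps 1, 2, 3, 4, 7, 8).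

Most likely to fail, first: step 8. Enantiocontrol by the counter-anion over an unstabilised tertiary cation has no direct precedent in this silylium mode, and elimination of the cation or loss of the allylsilane to stray acid would lower the yield. The fallback sets out from 21 and comes back at 24, and replaces catalyst control by resolution through the fixed side-chain centres. Compound 21 is treated with 2-methylallyltrimethylsilane and achiral Me3SiNTf2 (5 mol%) in CH2Cl2 at −78 °C; 22 forms and cyclizes without facial bias to 23 and its ring-antipodal partner (2S,3R)-3-methyl-5-[(1R,4aR,8aR)-5,5,8a-trimethyl-2-methylidenedecahydronaphthalen-1-yl]-2-[(trimethylsilyl)oxy]pentyl acetate F1. Methanolysis (citric acid, MeOH) gives 24 together with (2S,3R)-2-hydroxy-3-methyl-5-[(1R,4aR,8aR)-5,5,8a-trimethyl-2-methylidenedecahydronaphthalen-1-yl]pentyl acetate F2. The two are diastereomers and are separated by preparative HPLC, at the price of at most half of the material.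

Second: step 4. Silylmethylcopper may add sluggishly to an unactivated terminal alkyne, and iodine can attack the new allylsilane. The fallback sets out from 8 and comes back at 10, and builds the same alkene by borylcupration and electrophilic trapping. Compound 8 is treated with B2pin2, CuCl (10 mol%), Xantphos and NaOt-Bu in THF; syn-addition gives [(1Z,5E)-10-methoxy-6,10-dimethyl-1-(4,4,5,5-tetramethyl-1,3,2-dioxaborolan-2-yl)undeca-1,5-dien-2-yl]copper F3, which is alkylated in the flask by (iodomethyl)trimethylsilane to 2-[(1Z,5E)-10-methoxy-6,10-dimethyl-2-[(trimethylsilyl)methyl]undeca-1,5-dien-1-yl]-4,4,5,5-tetramethyl-1,3,2-dioxaborolane F4. Iododeboronation with retention (NaOH, I2, THF, 0 °C) then gives 10.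

Third: step 7. The primary acetate next to a free hydroxyl may migrate or hydrolyse under the aqueous base of the coupling. The fallback sets out from 14 and 10 and comes back at 21, and carries C15 as a silyl ether through the coupling so that the acetate is put on last. The crotylborane 17 (made from 14 as in step 6) is added to commercial (tert-butyldimethylsilyloxy)acetaldehyde to give (2S,3R)-2-[bis(isopinocampheyl)boryloxy]-1-[(tert-butyldimethylsilyl)oxy]-3-methylpent-4-ene F5, freed by ethanolamine to (2S,3R)-1-[(tert-butyldimethylsilyl)oxy]-3-methylpent-4-en-2-ol F6. Hydroboration with 9-BBN gives (2S,3R)-5-(9-borabicyclo[3.3.1]nonan-9-yl)-2-(9-borabicyclo[3.3.1]nonan-9-yloxy)-1-[(tert-butyldimethylsilyl)oxy]-3-methylpentane F7, which is coupled with 10 under the conditions of step 7 to (2S,3R,6Z,10E)-1-[(tert-butyldimethylsilyl)oxy]-15-methoxy-3,11,15-trimethyl-7-[(trimethylsilyl)methyl]hexadeca-6,10-dien-2-ol F8. Bu4NF buffered with AcOH (THF, 0 °C) gives (2S,3R,6Z,10E)-15-methoxy-3,11,15-trimethyl-7-[(trimethylsilyl)methyl]hexadeca-6,10-diene-1,2-diol F9, and AcCl with 2,4,6-collidine (CH2Cl2, −78 °C) acetylates the primary hydroxyl only, giving 21.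

**Further compounds**
F1 | step 8 | (2S,3R)-3-methyl-5-[(1R,4aR,8aR)-5,5,8a-trimethyl-2-methylidenedecahydronaphthalen-1-yl]-2-[(trimethylsilyl)oxy]pentyl acetate | C=C1CC[C@@H]2C(C)(C)CCC[C@@]2(C)[C@@H]1CC[C@@H](C)[C@H](O[Si](C)(C)C)COC(C)=O
F2 | step 8 | (2S,3R)-2-hydroxy-3-methyl-5-[(1R,4aR,8aR)-5,5,8a-trimethyl-2-methylidenedecahydronaphthalen-1-yl]pentyl acetate | C=C1CC[C@@H]2C(C)(C)CCC[C@@]2(C)[C@@H]1CC[C@@H](C)[C@H](O)COC(C)=O
F3 | step 4 | [(1Z,5E)-10-methoxy-6,10-dimethyl-1-(4,4,5,5-tetramethyl-1,3,2-dioxaborolan-2-yl)undeca-1,5-dien-2-yl]copper | COC(C)(C)CCC/C(C)=C/CC/C([Cu])=C/B1OC(C)(C)C(C)(C)O1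
F4 | step 4 | 2-[(1Z,5E)-10-methoxy-6,10-dimethyl-2-[(trimethylsilyl)methyl]undeca-1,5-dien-1-yl]-4,4,5,5-tetramethyl-1,3,2-dioxaborolane | COC(C)(C)CCC/C(C)=C/CC/C(C[Si](C)(C)C)=C/B1OC(C)(C)C(C)(C)O1
F5 | step 7 | (2S,3R)-2-[bis(isopinocampheyl)boryloxy]-1-[(tert-butyldimethylsilyl)oxy]-3-methylpent-4-ene | C=C[C@@H](C)[C@H](OB([C@@H]1C[C@@H]2C[C@H]([C@H]1C)C2(C)C)[C@@H]1C[C@@H]2C[C@H]([C@H]1C)C2(C)C)CO[Si](C)(C)C(C)(C)C
F6 | step 7 | (2S,3R)-1-[(tert-butyldimethylsilyl)oxy]-3-methylpent-4-en-2-ol | C=C[C@@H](C)[C@H](O)CO[Si](C)(C)C(C)(C)C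
F7 | step 7 | (2S,3R)-5-(9-borabicyclo[3.3.1]nonan-9-yl)-2-(9-borabicyclo[3.3.1]nonan-9-yloxy)-1-[(tert-butyldimethylsilyl)oxy]-3-methylpentane | C(C[C@@H](C)[C@H](OB1C2CCCC1CCC2)CO[Si](C)(C)C(C)(C)C)B1C2CCCC1CCC2
F8 | step 7 | (2S,3R,6Z,10E)-1-[(tert-butyldimethylsilyl)oxy]-15-methoxy-3,11,15-trimethyl-7-[(trimethylsilyl)methyl]hexadeca-6,10-dien-2-ol | COC(C)(C)CCC/C(C)=C/CC/C(C[Si](C)(C)C)=C/CC[C@@H](C)[C@H](O)CO[Si](C)(C)C(C)(C)C
F9 | step 7 | (2S,3R,6Z,10E)-15-methoxy-3,11,15-trimethyl-7-[(trimethylsilyl)methyl]hexadeca-6,10-diene-1,2-diol | COC(C)(C)CCC/C(C)=C/CC/C(C[Si](C)(C)C)=C/CC[C@@H](C)[C@H](O)CO
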